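The route rests on forming C12–C13 and C11–C4 in one flask (serrulatane numbering: ring CH–CH3 is C1, the ring CH bearing the side chain is C4, the phenol carbons are C7 and C8, the side-chain CH is C11, its CH2O carbon is C18, and the chain runs C12 to C16). C11 carries C18 and lies between C12 and benzylic C4, which is para, through C4a, to the C7 oxygen of the aromatic ring. With C18 as an acyl oxazolidinone, C12 becomes a Michael acceptor and C11 an enolate carbon, while the C7 oxygen stabilises a C4 cation. A side-chain Grignard reagent, a flat N-acryloyl oxazolidinone and a tetralyl acetate are thus united, setting C11 and C4.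

Key step: step 10

Remark: in step 2 the ligand antipode that delivers the (R)-acid is used; if a first run shows the opposite sense, the other antipode is taken.

Step 1
Reactants: 1 1-(2,3-dimethoxyphenyl)ethan-1-one
Product: 2 (E)-4-(2,3-dimethoxyphenyl)pent-3-enoic acid
Conditions: Ph3P+CH2CH2CO2H Br−, KOt-Bu (3 equiv), THF, 0 °C → reflux; HCl aq.; E isomer crystallised
Reagents that add atoms: (2-carboxyethyl)triphenylphosphonium bromide, OC(=O)CC[P+](c1ccccc1)(c1ccccc1)c1ccccc1.[Br-]
Why: Wittig olefination of the aryl methyl ketone with the carboxylate-bearing ylide should give the β,γ-unsaturated acid directly, with the E isomer (aryl trans to CH2CO2H) expected to predominate; no stereocenter is formed.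

Step 2
Reactants: 2 (E)-4-(2,3-dimethoxyphenyl)pent-3-enoic acid
Product: 3 (R)-4-(2,3-dimethoxyphenyl)pentanoic acid
Conditions: H2 (6 atm), [Ir(cod)(spiro-phosphine-oxazoline)]BArF (1 mol%), Et3N (0.5 equiv), MeOH, rt
Reagents that add atoms: none
Why: Carboxylate-directed iridium-catalysed asymmetric hydrogenation of a β,γ-unsaturated acid, in which the chiral spiro P,N ligand sets the benzylic stereocenter (C1) as R.

Step 3
Reactants: 3 (R)-4-(2,3-dimethoxyphenyl)pentanoic acid
Product: 4 (R)-5,6-dimethoxy-4-methyl-3,4-dihydronaphthalen-1(2H)-one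
Conditions: Eaton's reagent (P2O5/MeSO3H), rt → 40 °C
Reagents that add atoms: none
Why: Intramolecular Friedel–Crafts acylation closes the six-membered ring at the only free ortho position, which is para to a methoxy group, and does not touch the benzylic stereocenter.

Step 4
Reactants: 4 (R)-5,6-dimethoxy-4-methyl-3,4-dihydronaphthalen-1(2H)-one
Product: 5 (4R)-5,6-dimethoxy-4-methyl-1,2,3,4-tetrahydronaphthalen-1-ol (both epimers at the carbinol carbon)
Conditions: NaBH4, MeOH, 0 °C
Reagents that add atoms: none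
Why: Borohydride reduction of the aryl ketone; the carbinol carbon (serrulatane C4) is formed as an epimer mixture, which does not matter because it is ionised in step 10.

Step 5
Reactants: 5 (4R)-5,6-dimethoxy-4-methyl-1,2,3,4-tetrahydronaphthalen-1-ol
Product: 6 (4R)-5,6-dimethoxy-4-methyl-1,2,3,4-tetrahydronaphthalen-1-yl acetate (both epimers at the acetoxy carbon)
Conditions: Ac2O, Et3N, DMAP (cat.), CH2Cl2, 0 °C; used without chromatography
Reagents that add atoms: acetic anhydride, CC(=O)OC(C)=O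
Why: DMAP-catalysed acetylation turns the benzylic hydroxyl into a leaving group for SN1 ionisation; no stereocenter is set.

Step 6
Reactants: 7 (S)-3-bromo-2-methylpropan-1-ol
Product: 8 (S)-(3-bromo-2-methylpropoxy)(tert-butyl)dimethylsilane
Conditions: TBSCl, imidazole, DMF, rt
Reagents that add atoms: tert-butyldimethylsilyl chloride, CC(C)(C)[Si](C)(C)Cl
Why: Standard silylation of the primary alcohol; the chiral-pool stereocenter (C15) is untouched.

Step 7
Reactants: 8 (S)-(3-bromo-2-methylpropoxy)(tert-butyl)dimethylsilane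
Product: 10 (R)-4-((tert-butyldimethylsilyl)oxy)-3-methylbutan-1-ol, via Grignard reagent 9 (not isolated)
Conditions: Mg, THF, rt; then (CH2O)n, 0 °C → rt; NH4Cl aq.
Reagents that add atoms: formaldehyde (from paraformaldehyde), C=O
Why: One-carbon homologation by Grignard addition to formaldehyde; the stereocenter is not involved, and its descriptor changes from S to R only because the priorities change.

Step 8
Reactants: 10 (R)-4-((tert-butyldimethylsilyl)oxy)-3-methylbutan-1-ol
Product: 11 (R)-(4-bromo-2-methylbutoxy)(tert-butyl)dimethylsilane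
Conditions: CBr4, PPh3, CH2Cl2, 0 °C
Reagents that add atoms: carbon tetrabromide, BrC(Br)(Br)Br
Why: Appel bromination of the primary alcohol under neutral conditions that the silyl ether tolerates.

Step 9
Reactants: 12 (R)-4-benzyloxazolidin-2-one
Product: 13 (R)-3-acryloyl-4-benzyloxazolidin-2-one
Conditions: acryloyl chloride, Et3N, LiCl, THF, −20 °C → rt
Reagents that add atoms: acryloyl chloride, C=CC(=O)Cl
Why: Mild N-acylation of the oxazolidinone (LiCl/amine protocol), which avoids a strongly basic anion and so limits polymerisation of the acryloyl group.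

Step 10
Reactants: 6 (4R)-5,6-dimethoxy-4-methyl-1,2,3,4-tetrahydronaphthalen-1-yl acetate; 11 (R)-(4-bromo-2-methylbutoxy)(tert-butyl)dimethylsilane; 13 (R)-3-acryloyl-4-benzyloxazolidin-2-one
Product: 17 (R)-4-benzyl-3-[(2S,6R)-7-((tert-butyldimethylsilyl)oxy)-2-((1S,4R)-5,6-dimethoxy-4-methyl-1,2,3,4-tetrahydronaphthalen-1-yl)-6-methylheptanoyl]oxazolidin-2-one, via Grignard reagent 14 (not isolated), via magnesium enolate 15 (not isolated), via titanium enolate 16 (not isolated)
Conditions: 11, Mg, Et2O; CuBr·SMe2, Me2S/Et2O, −40 °C; 13, CH2Cl2, −78 °C; TiCl4, −78 °C; then 6, CH2Cl2, −78 → −30 °C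
Reagents that add atoms: none
Why: Proposed new method: a three-component conjugate addition/SN1 alkylation in one flask, whose closest known relatives are copper-mediated Grignard additions to N-enoyl oxazolidinones with in-situ enolate trapping and the SN1 alkylation of chlorotitanium imide enolates (or silyl enol ethers, Reetz type) with stabilised carbocations. The organocopper from 14 should add to C12 of the s-cis-chelated acrylimide 13, which forms the C12–C13 bond and the chelated (Z)-enolate 15; TiCl4 should then exchange magnesium for titanium (16) and ionise both epimers of 6 to the same C4 benzylic cation, stabilised by the para C7 oxygen, which the enolate carbon C11 captures. No ring is closed. C11 is controlled by the auxiliary: its benzyl group shields one face of the chelated (Z)-enolate, so C4 enters anti to it in the Evans sense and the (R)-auxiliary should give 11S. C4 is controlled by the ring: peri strain with the C8 methoxy group holds the C1 methyl pseudoaxial, and axial attack on the cation from the opposite face should give the 1,4-trans tetralin (4S). The step needs 1,4- over 1,2-addition and C-alkylation over E1 loss to the dihydronaphthalene, which copper, low temperature and the amine-free, weakly basic titanium enolate should secure.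

Step 11
Reactants: 17 (R)-4-benzyl-3-[(2S,6R)-7-((tert-butyldimethylsilyl)oxy)-2-((1S,4R)-5,6-dimethoxy-4-methyl-1,2,3,4-tetrahydronaphthalen-1-yl)-6-methylheptanoyl]oxazolidin-2-one
Product: 18 (2S,6R)-7-((tert-butyldimethylsilyl)oxy)-2-[(1S,4R)-5,6-dimethoxy-4-methyl-1,2,3,4-tetrahydronaphthalen-1-yl]-6-methylheptan-1-ol
Conditions: LiBH4, MeOH (1 equiv), Et2O, 0 °C
Reagents that add atoms: none
Why: Reductive cleavage of the N-acyl oxazolidinone by hydride attack on the exocyclic carbonyl should give the primary alcohol (C18) without epimerising C11 and return the auxiliary.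

Step 12
Reactants: 18 (2S,6R)-7-((tert-butyldimethylsilyl)oxy)-2-[(1S,4R)-5,6-dimethoxy-4-methyl-1,2,3,4-tetrahydronaphthalen-1-yl]-6-methylheptan-1-ol
Product: 20 (5R,8S)-8-[(2S,6R)-7-((tert-butyldimethylsilyl)oxy)-1-hydroxy-6-methylheptan-2-yl]-3,4-dimethoxy-5-methyl-5,6,7,8-tetrahydronaphthalene-2-carboxylic acid, via dilithio species 19 (not isolated)
Conditions: n-BuLi (3.5 equiv), TMEDA, THF, 0 °C; CO2, −78 °C → rt; HCl aq.
Reagents that add atoms: carbon dioxide, O=C=O
Why: Directed ortho metalation, in which the C7 methoxy group directs lithiation to C6, the only ring hydrogen ortho to an oxygen, followed by carboxylation; the alcohol is carried as its lithium alkoxide.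

Step 13
Reactants: 20 (5R,8S)-8-[(2S,6R)-7-((tert-butyldimethylsilyl)oxy)-1-hydroxy-6-methylheptan-2-yl]-3,4-dimethoxy-5-methyl-5,6,7,8-tetrahydronaphthalene-2-carboxylic acid
Product: 21 (5R,8S)-8-[(2S,6R)-1,7-dihydroxy-6-methylheptan-2-yl]-3,4-dihydroxy-5-methyl-5,6,7,8-tetrahydronaphthalene-2-carboxylic acid
Conditions: BBr3 (8 equiv), CH2Cl2, −78 → 0 °C; H2O, 0 °C; handled under argon
Reagents that add atoms: none
Why: Lewis-acid cleavage of both aryl methyl ethers and of the silyl ether with BBr3, kept at or below 0 °C so that the primary alcohols return as alcohols on hydrolysis; no stereocenter is affected.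

Step 14
Reactants: 21 (5R,8S)-8-[(2S,6R)-1,7-dihydroxy-6-methylheptan-2-yl]-3,4-dihydroxy-5-methyl-5,6,7,8-tetrahydronaphthalene-2-carboxylic acid
Product: 22 (5R,8S)-8-[(2S,6R)-1,7-diacetoxy-6-methylheptan-2-yl]-3,4-dihydroxy-5-methyl-5,6,7,8-tetrahydronaphthalene-2-carboxylic acid (CNP0245723.1)
Conditions: Novozym 435 (CAL-B), vinyl acetate (6 equiv), THF, 40 °C
Reagents that add atoms: vinyl acetate, C=COC(C)=O
Why: Lipase-catalysed transesterification with vinyl acetate should acylate the two primary aliphatic hydroxyls and leave the phenols and the carboxylic acid free (chemoselective enzymatic acylation).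

Compound list
1 | 1-(2,3-dimethoxyphenyl)ethan-1-one | CC(=O)c1cccc(OC)c1OC | starting material
2 | (E)-4-(2,3-dimethoxyphenyl)pent-3-enoic acid | C/C(=C\CC(=O)O)c1cccc(OC)c1OC | intermediate
3 | (R)-4-(2,3-dimethoxyphenyl)pentanoic acid | OC(=O)CC[C@@H](C)c1cccc(OC)c1OC | intermediate
4 | (R)-5,6-dimethoxy-4-methyl-3,4-dihydronaphthalen-1(2H)-one | O=C1CC[C@@H](C)c2c1ccc(OC)c2OC | intermediate
5 | (4R)-5,6-dimethoxy-4-methyl-1,2,3,4-tetrahydronaphthalen-1-ol, both C1 epimers | OC1CC[C@@H](C)c2c1ccc(OC)c2OC | intermediate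
6 | (4R)-5,6-dimethoxy-4-methyl-1,2,3,4-tetrahydronaphthalen-1-yl acetate, both C1 epimers | CC(=O)OC1CC[C@@H](C)c2c1ccc(OC)c2OC | intermediate
7 | (S)-3-bromo-2-methylpropan-1-ol | OC[C@H](C)CBr | starting material
8 | (S)-(3-bromo-2-methylpropoxy)(tert-butyl)dimethylsilane | CC(C)(C)[Si](C)(C)OC[C@H](C)CBr | intermediate
9 | (S)-[3-((tert-butyldimethylsilyl)oxy)-2-methylpropyl]magnesium bromide | CC(C)(C)[Si](C)(C)OC[C@H](C)C[Mg]Br | intermediate (not isolated)
10 | (R)-4-((tert-butyldimethylsilyl)oxy)-3-methylbutan-1-ol | CC(C)(C)[Si](C)(C)OC[C@H](C)CCO | intermediate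
11 | (R)-(4-bromo-2-methylbutoxy)(tert-butyl)dimethylsilane | CC(C)(C)[Si](C)(C)OC[C@H](C)CCBr | intermediate
12 | (R)-4-benzyloxazolidin-2-one | O=C1N[C@H](Cc2ccccc2)CO1 | starting material
13 | (R)-3-acryloyl-4-benzyloxazolidin-2-one | C=CC(=O)N1[C@H](Cc2ccccc2)COC1=O | intermediate
14 | (R)-[4-((tert-butyldimethylsilyl)oxy)-3-methylbutyl]magnesium bromide | CC(C)(C)[Si](C)(C)OC[C@H](C)CC[Mg]Br | intermediate (not isolated)
15 | bromomagnesium (Z)-enolate of (R)-4-benzyl-3-[(R)-6-((tert-butyldimethylsilyl)oxy)-5-methylhexanoyl]oxazolidin-2-one | CC(C)(C)[Si](C)(C)OC[C@H](C)CCC/C=C(\O[Mg]Br)N1[C@H](Cc2ccccc2)COC1=O | intermediate (not isolated)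
16 | trichlorotitanium (Z)-enolate of the same imide | CC(C)(C)[Si](C)(C)OC[C@H](C)CCC/C=C(\O[Ti](Cl)(Cl)Cl)N1[C@H](Cc2ccccc2)COC1=O | intermediate (not isolated)
17 | (R)-4-benzyl-3-[(2S,6R)-7-((tert-butyldimethylsilyl)oxy)-2-((1S,4R)-5,6-dimethoxy-4-methyl-1,2,3,4-tetrahydronaphthalen-1-yl)-6-methylheptanoyl]oxazolidin-2-one | CC(C)(C)[Si](C)(C)OC[C@H](C)CCC[C@H](C(=O)N1[C@H](Cc2ccccc2)COC1=O)[C@@H]1CC[C@@H](C)c2c1ccc(OC)c2OC | intermediate
18 | (2S,6R)-7-((tert-butyldimethylsilyl)oxy)-2-[(1S,4R)-5,6-dimethoxy-4-methyl-1,2,3,4-tetrahydronaphthalen-1-yl]-6-methylheptan-1-ol | CC(C)(C)[Si](C)(C)OC[C@H](C)CCC[C@H](CO)[C@@H]1CC[C@@H](C)c2c1ccc(OC)c2OC | intermediate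
19 | dilithio species of 18 (lithium alkoxide at C18, aryllithium at C6) | CC(C)(C)[Si](C)(C)OC[C@H](C)CCC[C@H](CO[Li])[C@@H]1CC[C@@H](C)c2c1cc([Li])c(OC)c2OC | intermediate (not isolated)
20 | (5R,8S)-8-[(2S,6R)-7-((tert-butyldimethylsilyl)oxy)-1-hydroxy-6-methylheptan-2-yl]-3,4-dimethoxy-5-methyl-5,6,7,8-tetrahydronaphthalene-2-carboxylic acid | CC(C)(C)[Si](C)(C)OC[C@H](C)CCC[C@H](CO)[C@@H]1CC[C@@H](C)c2c1cc(C(=O)O)c(OC)c2OC | intermediate
21 | (5R,8S)-8-[(2S,6R)-1,7-dihydroxy-6-methylheptan-2-yl]-3,4-dihydroxy-5-methyl-5,6,7,8-tetrahydronaphthalene-2-carboxylic acid | OC[C@H](C)CCC[C@H](CO)[C@@H]1CC[C@@H](C)c2c1cc(C(=O)O)c(O)c2O | intermediate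
22 | (5R,8S)-8-[(2S,6R)-1,7-diacetoxy-6-methylheptan-2-yl]-3,4-dihydroxy-5-methyl-5,6,7,8-tetrahydronaphthalene-2-carboxylic acid | CC(=O)OC[C@H](C)CCC[C@H](COC(C)=O)[C@@H]1CC[C@@H](C)c2c1cc(C(=O)O)c(O)c2O | target

Total step count: 14
Longest linear sequence: 10 steps (steps 1–5 and 10–14)

Steps most likely to fail

Step 10 (Proposed new method). What may go wrong: the first-formed enolate may add to a second molecule of 13 (oligomerisation); the C4 cation may lose a proton to the dihydronaphthalene faster than it is captured; or chelation may be incomplete in the ethereal medium, so that facial control at C11 erodes. The fallback uses known chemistry only, sets out from 6 and returns at 18. Acetate 6 is alkylated in an SN1 Mukaiyama-type reaction with 1,1-bis(trimethylsilyloxy)ethene (cat. TMSOTf, CH2Cl2, −78 °C; the same ring control should give the trans product) to 2-[(1S,4R)-5,6-dimethoxy-4-methyl-1,2,3,4-tetrahydronaphthalen-1-yl]acetic acid F1. DCC/DMAP coupling of F1 with 12 gives (R)-4-benzyl-3-{2-[(1S,4R)-5,6-dimethoxy-4-methyl-1,2,3,4-tetrahydronaphthalen-1-yl]acetyl}oxazolidin-2-one F2. Evans titanium-enolate benzyloxymethylation (TiCl4, i-Pr2NEt, BnOCH2Cl, CH2Cl2, 0 °C) sets C11 and gives (R)-4-benzyl-3-{(2S)-3-(benzyloxy)-2-[(1S,4R)-5,6-dimethoxy-4-methyl-1,2,3,4-tetrahydronaphthalen-1-yl]propanoyl}oxazolidin-2-one F3. LiBH4 gives (2R)-3-(benzyloxy)-2-[(1S,4R)-5,6-dimethoxy-4-methyl-1,2,3,4-tetrahydronaphthalen-1-yl]propan-1-ol F4 and returns 12. I2, PPh3 and imidazole give (1S,4R)-1-[(2S)-1-(benzyloxy)-3-iodopropan-2-yl]-5,6-dimethoxy-4-methyl-1,2,3,4-tetrahydronaphthalene F5. Copper-catalysed alkyl–alkyl coupling of F5 with Grignard reagent 14 (Li2CuCl4 cat., THF–NMP, 0 °C) still forms C12–C13 between the two fragments and gives tert-butyl{[(2R,6S)-7-(benzyloxy)-6-[(1S,4R)-5,6-dimethoxy-4-methyl-1,2,3,4-tetrahydronaphthalen-1-yl]-2-methylheptyl]oxy}dimethylsilane F6. Hydrogenolysis (H2, Pd/C, EtOAc) then removes the benzyl group and gives 18.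

Step 12. What may go wrong: metalation may be slow or go astray (attack at the silyl ether, benzylic deprotonation) because the lithium alkoxide aggregates the base. The fallback sets out from 18 and returns at 20. Electrophilic bromination (NBS, MeCN, 0 °C) ortho to the C7 methoxy group gives (2S,6R)-2-[(1S,4R)-7-bromo-5,6-dimethoxy-4-methyl-1,2,3,4-tetrahydronaphthalen-1-yl]-7-((tert-butyldimethylsilyl)oxy)-6-methylheptan-1-ol F7. Bromine–lithium exchange (n-BuLi, 2.2 equiv, THF, −78 °C) followed by CO2 gives 20, so that the site of metalation is fixed by the halogen and not by C–H acidity.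

Step 14. What may go wrong: acylation of the hindered C18 hydroxyl may stall at the monoacetate, or acyl groups may drift to the phenols. The fallback sets out from 21 and returns at 22. Exhaustive acetylation (Ac2O, pyridine, DMAP; aqueous work-up to hydrolyse the mixed anhydride) gives (5R,8S)-3,4-diacetoxy-8-[(2S,6R)-1,7-diacetoxy-6-methylheptan-2-yl]-5-methyl-5,6,7,8-tetrahydronaphthalene-2-carboxylic acid F8. The two aryl acetates are then cleaved selectively (NH4OAc, aqueous MeOH, rt), which should leave the alkyl acetates and give 22.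

Further compounds
F1 | step 10 | 2-[(1S,4R)-5,6-dimethoxy-4-methyl-1,2,3,4-tetrahydronaphthalen-1-yl]acetic acid | OC(=O)C[C@@H]1CC[C@@H](C)c2c1ccc(OC)c2OC
F2 | step 10 | (R)-4-benzyl-3-{2-[(1S,4R)-5,6-dimethoxy-4-methyl-1,2,3,4-tetrahydronaphthalen-1-yl]acetyl}oxazolidin-2-one | O=C(C[C@@H]1CC[C@@H](C)c2c1ccc(OC)c2OC)N1[C@H](Cc2ccccc2)COC1=O
F3 | step 10 | (R)-4-benzyl-3-{(2S)-3-(benzyloxy)-2-[(1S,4R)-5,6-dimethoxy-4-methyl-1,2,3,4-tetrahydronaphthalen-1-yl]propanoyl}oxazolidin-2-one | O=C([C@H](COCc1ccccc1)[C@@H]1CC[C@@H](C)c2c1ccc(OC)c2OC)N1[C@H](Cc2ccccc2)COC1=O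
F4 | step 10 | (2R)-3-(benzyloxy)-2-[(1S,4R)-5,6-dimethoxy-4-methyl-1,2,3,4-tetrahydronaphthalen-1-yl]propan-1-ol | OC[C@H](COCc1ccccc1)[C@@H]1CC[C@@H](C)c2c1ccc(OC)c2OC
F5 | step 10 | (1S,4R)-1-[(2S)-1-(benzyloxy)-3-iodopropan-2-yl]-5,6-dimethoxy-4-methyl-1,2,3,4-tetrahydronaphthalene | IC[C@H](COCc1ccccc1)[C@@H]1CC[C@@H](C)c2c1ccc(OC)c2OC
F6 | step 10 | tert-butyl{[(2R,6S)-7-(benzyloxy)-6-[(1S,4R)-5,6-dimethoxy-4-methyl-1,2,3,4-tetrahydronaphthalen-1-yl]-2-methylheptyl]oxy}dimethylsilane | CC(C)(C)[Si](C)(C)OC[C@H](C)CCC[C@H](COCc1ccccc1)[C@@H]1CC[C@@H](C)c2c1ccc(OC)c2OC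
F7 | step 12 | (2S,6R)-2-[(1S,4R)-7-bromo-5,6-dimethoxy-4-methyl-1,2,3,4-tetrahydronaphthalen-1-yl]-7-((tert-butyldimethylsilyl)oxy)-6-methylheptan-1-ol | CC(C)(C)[Si](C)(C)OC[C@H](C)CCC[C@H](CO)[C@@H]1CC[C@@H](C)c2c1cc(Br)c(OC)c2OC
F8 | step 14 | (5R,8S)-3,4-diacetoxy-8-[(2S,6R)-1,7-diacetoxy-6-methylheptan-2-yl]-5-methyl-5,6,7,8-tetrahydronaphthalene-2-carboxylic acid | CC(=O)OC[C@H](C)CCC[C@H](COC(C)=O)[C@@H]1CC[C@@H](C)c2c1cc(C(=O)O)c(OC(C)=O)c2OC(C)=O
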